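## Analysis of the target

Target 10 is an open-chain mixed ester made of two pieces. One is a 4-hydroxy-3,5-dimethoxyphenyl ring carrying the chain Cα=Cβ–Cγ(H2)–O. The other is 3-hydroxy-3-methylglutaric acid, with one carboxyl group esterified by the Cγ oxygen and the other free.

The only stereocentre is C3 of the pentanedioate chain, a tertiary carbinol bearing CH3, OH and two CH2C(=O) arms. With the priorities OH > CH2CO2R > CH2CO2H > CH3, the SMILES reads as (3R). The two arms differ only as ester and acid, so any acyl transfer between the carboxyl groups through the symmetric cyclic anhydride erases the stereocentre. The second stereo-element is the Z geometry of Cα=Cβ, the less stable isomer of a styrene-type alkene.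

The fragile part is the para-hydroxycinnamyl ester. The phenoxide can push the carboxylate out through the ring and the alkene, the allylic C–O bond is ionised by zerovalent palladium and cleaved by hydrogenolysis, and the Z alkene isomerises easily. The phenol is also oxidised readily, and the β-hydroxy carbonyl unit does not tolerate strong base.

The difficulty is therefore to obtain one defined carboxyl group, one enantiomer and one alkene geometry in a molecule that should see very little base, acid or metal. The plan rests on the bond between ring carbon C4 (para to the OH) and Cα, and on the fact that the Z alkene Cα=Cβ is the syn-hydrogenation product of an alkyne. With a triple bond in that position, the half ester is a robust propargyl ester that can be joined to the ring by aryl–alkyne coupling.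

## Retrosynthetic reasoning

**10 to 9.** The Z alkene of 10 is traced back to the triple bond of aryl alkyne 9. No skeletal bond is cut; two hydrogen atoms are removed. This is placed last so that the labile Z-4-hydroxycinnamyl ester exists only in the final product. The forward reaction has to add one equivalent of hydrogen to one face of the alkyne and stop, without cleaving the allylic C–O bond.

**9 to 2 and 8.** The bond between ring carbon C4 and Cα is cut, giving aryl iodide 2 and terminal alkyne 8. This is the one carbon–carbon bond that joins two fully functionalised halves, and both halves are small and stable. Alkyne 8 already holds the complete half ester with its stereocentre. Cutting the ester C–O bond instead would require a protected, differentiated glutarate and a labile aryl-substituted unsaturated alcohol. Cutting inside the glutarate would move the creation of the stereocentre to a late stage. The forward reaction is an aryl–alkyne cross-coupling that must tolerate a free phenol, a free acid and a tertiary alcohol, and must leave the ester on its own carboxyl group.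

**8 to 6.** The free carboxyl group of 8 is traced back to the primary alcohol of hydroxy ester 6, through aldehyde 7. In 6 the two arms on the carbinol carbon differ in oxidation state, so the stereocentre no longer depends on telling two like carboxyl groups apart. The forward oxidation must take a primary alcohol to the acid beside a tertiary alcohol, an ester and a terminal alkyne. The shorter idea, enantioselective mono-esterification of a symmetric C6 diacid derivative, was set aside. It would have to distinguish CH3 from OH at a quaternary carbon, which is not dependable for this substitution pattern, and a half ester made that way cannot be upgraded by separating diastereomers.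

**6 to 3 and 4.** The O–CH2 bond of the propargyl ester is cut, giving carboxylate 5 and bromide 4. Carboxylate 5 is the saponification product of lactone 3. Lactone 3 already carries the stereocentre in the required sense: its carbonyl arm becomes the ester arm and its CH2CH2O arm becomes the acid arm, so (R) in 3 maps to (R) in 8 and in 10. The forward reaction is a carboxylate O-alkylation in which no bond to C3 is touched.

**2 to 1.** The C4–I bond of 2 is cut, leading to phenol 1. The forward iodination must go para to the hydroxyl group, which both blocked ortho positions favour.

## Alternatives that were turned down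

**Alternative 1: homologation of a C5 hydroxy diacid by Wolff rearrangement.**
- Disconnection: the bond between the ester-side methylene C2 and the carbinol carbon C3, together with the ester C1–O bond. The glutarate is derived from (R)-citramalic acid A4, one carbon shorter, through diazoketone A2.
- Key step: under AgO2CPh and triethylamine in the dark, A2 loses N2, the quaternary carbon migrates with retention, and the ketene is captured by silyl-protected (Z)-sinapyl alcohol A3. The product is the fully protected target A1.
- For it: A4 is an inexpensive chiral-pool acid available in both enantiomeric forms. The ester forms under nearly neutral conditions. The Z alkene is made on the simple alcohol A3, where there is no allylic ester to hydrogenolyse; on these points it is stronger than the chosen route.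
- Against it: A2 requires differentiation of the two carboxyl groups of A4, protection of the tertiary alcohol, activation of a hindered α-oxygenated acid and an Arndt–Eistert sequence. The ketene must be trapped by about one equivalent of a precious, labile alcohol. A3 itself needs its own aryl–alkyne coupling and semi-hydrogenation. A1 carries three silicon protecting groups, and their removal by fluoride liberates the phenoxide on the finished Z-cinnamyl ester, which is when loss of the carboxylate is most likely.
- Comparison: the chosen route gives up the cheaper chiral source. In return it is less than half as long, uses no protecting groups and has no deprotection after the fragile ester appears.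

**Alternative 2: decarboxylative thioester aldol onto an acetoacetate.**
- Disconnection: the C3–C4 bond between the carbinol carbon and the acid-side methylene; the stereocentre is created in the same step.
- Key step: malonic acid half thioester A7 adds with loss of CO2 to the ketone of silyl-protected (Z)-sinapyl acetoacetate A6 under a chiral catalyst, giving thioester A5.
- For it: it mirrors the biosynthesis of the hydroxymethylglutarate unit and makes the stereocentre catalytically from achiral bulk chemicals. In this respect it is stronger than the chosen route, which buys its stereocentre.
- Against it: the ketone of A6 is flanked by an acidic methylene, so an amine catalyst forms the unreactive enolate instead of promoting addition. Such decarboxylative additions are established for aldehydes and activated ketones, not for a methyl ketone of this kind. The catalyst would have to distinguish CH3 from CH2CO2R on the carbonyl faces. The tertiary aldol can revert. A5 still needs selective hydrolysis of the thioester beside the allylic ester, then desilylation. A6 must be made from A3, so the Z alcohol is needed here as well.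
- Comparison: the only stereo-defining step would be unprecedented on this ketone class. The chosen route offers certainty of configuration and reactions of known type throughout.

**Alternative 3: Stille coupling of an acyloxymethylstannane with a Z-styryl iodide.**
- Disconnection: the Cβ–Cγ bond between the alkene and the oxygen-bearing methylene.
- Key step: (Z)-vinyl iodide A9 couples with the tributylstannylmethyl ester A10 of the protected chiral half ester under Pd2(dba)3, AsPh3 and CuI, with retention of geometry, giving protected target A8.
- For it: the Z geometry is fixed in a small vinyl iodide and transferred without any reduction, so over-reduction and hydrogenolysis cannot occur. On this point it is stronger than the chosen route.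
- Against it: transfer of an oxygenated sp3 carbon from tin is slow and competes with butyl transfer. The product A8 is a cinnamyl-type ester, which zerovalent palladium ionises readily to an allyl complex, with loss of the carboxylate and scrambling of the alkene geometry. A10 needs a doubly differentiated glutarate and stoichiometric tin. A8 again needs fluoride deprotection on the labile ester.
- Comparison: in the chosen route palladium meets only a primary propargylic ester, which ionises far more slowly, and the allylic ester appears after the last coupling. It is also shorter and free of tin.

Key step: step 4

Assumption: (R)-(−)-mevalonolactone (3) is bought as the single enantiomer; since no later step makes or breaks a bond at C3, its optical purity sets that of 10.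

## Route

Step 1
Reactants: 1 2,6-dimethoxyphenol
Product: 2 4-iodo-2,6-dimethoxyphenol
Conditions: I2 (1.0 equiv), NaHCO3 (1.2 equiv), THF/H2O 1:1, 0 °C to rt, dark
Reagents that add atoms: iodine, II
Why: Electrophilic aromatic iodination through the phenoxide present in the bicarbonate medium; the phenoxide oxygen is the strongest donor and both its ortho positions carry methoxy groups, so iodine should enter at C4, para to the oxygen. Low temperature and one equivalent of iodine limit one-electron oxidation of the electron-rich phenol.

Step 2
Reactants: 3 (R)-mevalonolactone; 4 propargyl bromide
Product: 6 prop-2-yn-1-yl (3R)-3,5-dihydroxy-3-methylpentanoate, via potassium (R)-mevalonate 5 (not isolated)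
Conditions: KOH (1.0 equiv), H2O, 40 °C, then evaporation to dryness; 4 (1.2 equiv), Bu4NBr (5 mol%), DMF, 0 °C to rt
Reagents that add atoms: potassium hydroxide, [K+].[OH-]
Why: Saponification opens the six-membered lactone to carboxylate 5, which is O-alkylated by the propargylic bromide in an SN2 reaction (carboxylate alkylation); the neutral primary and tertiary hydroxyl groups are not alkylated without a stronger base. No bond to C3 is made or broken, so the (R) configuration of 3 is carried over, with the lactone carbonyl arm becoming the ester arm.

Step 3
Reactants: 6 prop-2-yn-1-yl (3R)-3,5-dihydroxy-3-methylpentanoate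
Product: 8 (3R)-3-hydroxy-3-methyl-5-oxo-5-(prop-2-yn-1-yloxy)pentanoic acid, via aldehyde 7 (not isolated)
Conditions: TEMPO (20 mol%), PhI(OAc)2 (2.2 equiv), MeCN/H2O 1:1, 0 °C to rt
Reagents that add atoms: water, O
Why: Nitroxyl-mediated oxidation with PhI(OAc)2 as terminal oxidant (Epp–Widlanski conditions): the oxoammonium ion oxidises the primary alcohol to aldehyde 7, whose hydrate is oxidised on to the acid. The tertiary alcohol has no carbinol hydrogen and the ester and terminal alkyne are inert; C3 is untouched and stays (R).

Step 4
Reactants: 2 4-iodo-2,6-dimethoxyphenol; 8 (3R)-3-hydroxy-3-methyl-5-oxo-5-(prop-2-yn-1-yloxy)pentanoic acid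
Product: 9 (3R)-3-hydroxy-5-{[3-(4-hydroxy-3,5-dimethoxyphenyl)prop-2-yn-1-yl]oxy}-3-methyl-5-oxopentanoic acid
Conditions: 2 (1.1 equiv), Pd(PPh3)2Cl2 (3 mol%), CuI (5 mol%), Et3N (4 equiv), degassed THF, Ar, rt to 40 °C; aq. citric acid work-up
Reagents that add atoms: none
Why: Sonogashira coupling: Pd(PPh3)2Cl2 is reduced in the flask to zerovalent palladium, which inserts into the C4–I bond of 2, while CuI and Et3N turn the terminal alkyne of 8 into a copper acetylide that transmetalates to the arylpalladium iodide; reductive elimination then forms the aryl–C(sp) bond of 9 and returns zerovalent palladium. The closest known reaction type is the coupling of unprotected iodophenols with propargylic alcohols and propargylic carboxylates. No ring closes and no stereocentre is formed; C3 carries no acidic hydrogen and stays (R). The site of coupling is fixed by the position of the iodide, and carbon–carbon coupling is preferred over O-arylation because the soft acetylide, not a phenol or carboxylate oxygen, is transferred to palladium. Homocoupling of the alkyne is held back by strict exclusion of oxygen and a low loading of CuI. The carboxylic acid travels as its triethylammonium salt, which costs one extra equivalent of amine but should not interfere, and the primary propargylic carboxylate ionises only slowly towards zerovalent palladium near room temperature. Scrambling of the ester between the two carboxyl groups would require the carboxylate to expel the propargyl alkoxide, which is not expected at or below 40 °C.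

Step 5
Reactants: 9 (3R)-3-hydroxy-5-{[3-(4-hydroxy-3,5-dimethoxyphenyl)prop-2-yn-1-yl]oxy}-3-methyl-5-oxopentanoic acid
Product: 10 (3R)-3-hydroxy-5-{[(2Z)-3-(4-hydroxy-3,5-dimethoxyphenyl)prop-2-en-1-yl]oxy}-3-methyl-5-oxopentanoic acid
Conditions: H2 (1 atm), Pd/CaCO3 (5% Pd) poisoned with Pb(OAc)2, quinoline (0.5 equiv), EtOAc, rt, stopped after 1 equiv of H2
Reagents that add atoms: none
Why: Lindlar semi-hydrogenation: both hydrogen atoms are transferred from the poisoned palladium surface to the same face of the adsorbed alkyne, so the Z alkene should result; Pb(OAc)2 and quinoline weaken binding of the alkene so that it leaves the surface before saturation or hydrogenolysis of the allylic C–O bond. A non-nucleophilic solvent and a neutral to slightly acidic work-up avoid ionisation of the para-hydroxycinnamyl ester; C3 is not involved.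

## Compound list

1 | 2,6-dimethoxyphenol | COc1cccc(OC)c1O | starting material
2 | 4-iodo-2,6-dimethoxyphenol | COc1cc(I)cc(OC)c1O | intermediate
3 | (R)-mevalonolactone, (4R)-4-hydroxy-4-methyloxan-2-one | C[C@@]1(O)CCOC(=O)C1 | starting material
4 | propargyl bromide (3-bromoprop-1-yne) | C#CCBr | starting material
5 | potassium (3R)-3,5-dihydroxy-3-methylpentanoate | [K+].[O-]C(=O)C[C@](C)(O)CCO | intermediate
6 | prop-2-yn-1-yl (3R)-3,5-dihydroxy-3-methylpentanoate | C#CCOC(=O)C[C@](C)(O)CCO | intermediate
7 | prop-2-yn-1-yl (3R)-3-hydroxy-3-methyl-5-oxopentanoate | C#CCOC(=O)C[C@](C)(O)CC=O | intermediate
8 | (3R)-3-hydroxy-3-methyl-5-oxo-5-(prop-2-yn-1-yloxy)pentanoic acid | C#CCOC(=O)C[C@](C)(O)CC(=O)O | intermediate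
9 | (3R)-3-hydroxy-5-{[3-(4-hydroxy-3,5-dimethoxyphenyl)prop-2-yn-1-yl]oxy}-3-methyl-5-oxopentanoic acid | COc1cc(C#CCOC(=O)C[C@](C)(O)CC(=O)O)cc(OC)c1O | intermediate
10 | (3R)-3-hydroxy-5-{[(2Z)-3-(4-hydroxy-3,5-dimethoxyphenyl)prop-2-en-1-yl]oxy}-3-methyl-5-oxopentanoic acid | COc1cc(/C=C\COC(=O)C[C@](C)(O)CC(=O)O)cc(OC)c1O | target

Total step count: 5. Longest linear sequence: 4 steps (3 to 6 to 8 to 9 to 10); step 1 is a one-step side branch.

## Steps least certain to work

**Step 4 (key step).** The most likely failure is a slow oxidative addition. Under the amine the phenol is partly ionised, which makes the iodide-bearing ring very electron-rich, so copper-mediated dimerisation of the alkyne can overtake the coupling. A second risk is amine-promoted loss of the carboxylate from the product by ionisation through the para-hydroxyaryl alkyne. A third is ionisation of the propargylic C–O bond by zerovalent palladium if the mixture has to be heated.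

The fallback masks the phenol. It sets out from 2: TBSCl and imidazole in DMF should give tert-butyl(4-iodo-2,6-dimethoxyphenoxy)dimethylsilane F1. Coupling of F1 with 8 under the conditions of step 4 should give the silyl ether of 9, (3R)-5-{[3-(4-{[tert-butyl(dimethyl)silyl]oxy}-3,5-dimethoxyphenyl)prop-2-yn-1-yl]oxy}-3-hydroxy-3-methyl-5-oxopentanoic acid F2. Et3N·3HF in THF then removes the silyl group at the alkyne stage, where the ester is still robust, and the route is rejoined at 9.

**Step 5.** The reduction may run on to the saturated chain, cleave the allylic C–O bond by hydrogenolysis, or isomerise the Z alkene to E on the metal surface. The free acid can also bind the quinoline and change the poisoning of the catalyst.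

The fallback replaces catalytic hydrogenation by a metal reduction. It sets out from 9 and comes back at 10: zinc dust activated with Cu(OAc)2 and AgNO3 in aqueous isopropanol at room temperature (Boland reduction). This reduces aryl-conjugated alkynes to Z alkenes by electron transfer and protonation, uses neither H2 nor palladium, and does not reduce the alkene further. It makes no new compound (F0).

**Step 3.** Before the primary alcohol is oxidised, 6 can close back to the lactone with loss of the propargyl group in the aqueous, slightly acidic medium. The β-hydroxy aldehyde stage can also lose water.

The fallback separates the two oxidation stages and keeps the first one anhydrous. It sets out from 6: Dess–Martin periodinane with NaHCO3 in CH2Cl2 gives aldehyde 7, this time isolated. A Pinnick oxidation (NaClO2, NaH2PO4, 2-methyl-2-butene, tBuOH/H2O) then gives 8, where the route is rejoined. It makes no new compound (F0).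

**Step 2.** The δ-hydroxy ester 6 may relactonise during concentration or chromatography, again with loss of the propargyl group, so that little of it reaches step 3.

The fallback never sets the primary hydroxyl group free beside the ester. It sets out from salt 5:
- TBSCl (2.2 equiv) and imidazole in DMF give tert-butyldimethylsilyl (3R)-5-[(tert-butyldimethylsilyl)oxy]-3-hydroxy-3-methylpentanoate F3.
- K2CO3 in MeOH/H2O cleaves only the silyl ester, giving (3R)-5-[(tert-butyldimethylsilyl)oxy]-3-hydroxy-3-methylpentanoic acid F4.
- K2CO3 and 4 in DMF give prop-2-yn-1-yl (3R)-5-[(tert-butyldimethylsilyl)oxy]-3-hydroxy-3-methylpentanoate F5, which cannot lactonise.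
- CrO3 and H2SO4 in acetone at 0 °C (Jones oxidation) remove the primary silyl ether and oxidise the carbon to the acid in one operation.

The route is rejoined at 8, bypassing 6 and step 3.

## Further compounds

F1 | step 4 | tert-butyl(4-iodo-2,6-dimethoxyphenoxy)dimethylsilane | COc1cc(I)cc(OC)c1O[Si](C)(C)C(C)(C)C
F2 | step 4 | (3R)-5-{[3-(4-{[tert-butyl(dimethyl)silyl]oxy}-3,5-dimethoxyphenyl)prop-2-yn-1-yl]oxy}-3-hydroxy-3-methyl-5-oxopentanoic acid | COc1cc(C#CCOC(=O)C[C@](C)(O)CC(=O)O)cc(OC)c1O[Si](C)(C)C(C)(C)C
F0 | step 5 | none | none
F0 | step 3 | none | none
F3 | step 2 | tert-butyldimethylsilyl (3R)-5-[(tert-butyldimethylsilyl)oxy]-3-hydroxy-3-methylpentanoate | CC(C)(C)[Si](C)(C)OC(=O)C[C@](C)(O)CCO[Si](C)(C)C(C)(C)C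
F4 | step 2 | (3R)-5-[(tert-butyldimethylsilyl)oxy]-3-hydroxy-3-methylpentanoic acid | OC(=O)C[C@](C)(O)CCO[Si](C)(C)C(C)(C)C
F5 | step 2 | prop-2-yn-1-yl (3R)-5-[(tert-butyldimethylsilyl)oxy]-3-hydroxy-3-methylpentanoate | C#CCOC(=O)C[C@](C)(O)CCO[Si](C)(C)C(C)(C)C
A1 | alternative 1 | fully silyl-protected target (phenol tert-butyldimethylsilyl ether, tertiary triethylsilyl ether, 2-(trimethylsilyl)ethyl ester) | COc1cc(/C=C\COC(=O)C[C@](C)(O[Si](CC)(CC)CC)CC(=O)OCC[Si](C)(C)C)cc(OC)c1O[Si](C)(C)C(C)(C)C
A2 | alternative 1 | 2-(trimethylsilyl)ethyl 5-diazo-3-methyl-4-oxo-3-[(triethylsilyl)oxy]pentanoate, single enantiomer derived from A4 | [N-]=[N+]=CC(=O)[C@](C)(O[Si](CC)(CC)CC)CC(=O)OCC[Si](C)(C)C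
A3 | alternative 1 | (2Z)-3-(4-{[tert-butyl(dimethyl)silyl]oxy}-3,5-dimethoxyphenyl)prop-2-en-1-ol | COc1cc(/C=C\CO)cc(OC)c1O[Si](C)(C)C(C)(C)C
A4 | alternative 1 | (R)-citramalic acid, (2R)-2-hydroxy-2-methylbutanedioic acid | OC(=O)[C@](C)(O)CC(=O)O
A5 | alternative 2 | S-phenyl thioester of the phenol-silylated target | COc1cc(/C=C\COC(=O)C[C@](C)(O)CC(=O)Sc2ccccc2)cc(OC)c1O[Si](C)(C)C(C)(C)C
A6 | alternative 2 | (2Z)-3-(4-{[tert-butyl(dimethyl)silyl]oxy}-3,5-dimethoxyphenyl)prop-2-en-1-yl 3-oxobutanoate | COc1cc(/C=C\COC(=O)CC(C)=O)cc(OC)c1O[Si](C)(C)C(C)(C)C
A7 | alternative 2 | 3-oxo-3-(phenylsulfanyl)propanoic acid (malonic acid half thioester) | OC(=O)CC(=O)Sc1ccccc1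
A8 | alternative 3 | target protected as phenol tert-butyldimethylsilyl ether and 2-(trimethylsilyl)ethyl ester | COc1cc(/C=C\COC(=O)C[C@](C)(O)CC(=O)OCC[Si](C)(C)C)cc(OC)c1O[Si](C)(C)C(C)(C)C
A9 | alternative 3 | tert-butyl{4-[(Z)-2-iodoethenyl]-2,6-dimethoxyphenoxy}dimethylsilane | COc1cc(/C=C\I)cc(OC)c1O[Si](C)(C)C(C)(C)C
A10 | alternative 3 | (tributylstannyl)methyl 2-(trimethylsilyl)ethyl 3-hydroxy-3-methylpentanedioate, the enantiomer that maps onto 10 | CCCC[Sn](CCCC)(CCCC)COC(=O)C[C@](C)(O)CC(=O)OCC[Si](C)(C)C
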